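## Retrosynthetic overview
1. Last bond, C8–prenyl: the aromatic chromanone acid is released in the flask from its lactone. A ligand-controlled dearomatising prenylation then sets the quaternary C8.
2. C8–CH2: reductive alkylation of the tricyclic phenol with a cyclobutanecarbaldehyde. Both cyclobutane stereocentres are bought with (−)-verbenone.
3. Key disconnection, O1–C2: an enantioselective 6-endo oxa-Michael closure of an o-hydroxyaryl tigloyl ketone builds the dihydropyranone ring. It sets C2 and, after equilibration, C3. The coumarin lactone ties up O5, so only the oxygen next to C8 can close.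
4. Side-chain stereocentre: asymmetric conjugate reduction of the 4-pentylcoumarin. Its lactone is the only protecting group in the route (acid and 5-OH).
5. Ring order: benzene ring (phloroglucinol), then coumarin pyranone (Pechmann), then dihydropyranone (oxa-Michael), then lactone opened and benzene ring dearomatised. The cyclobutane comes ready-made.

Numbering: the core of the target and its ring-opened precursor is numbered as a chroman-4-one (O1, C2, C3, C4, C4a, C5 to C8, C8a). Names of the tricyclic lactones use pyrano[2,3-f]chromene numbering.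

Assumption: the ligand enantiomers written for steps 4 and 9 are assigned by analogy with the nearest known substrate classes; both antipodes are sold, and the mirror-image ligand is used if the first run shows the opposite sense.

## Route

Step 1
Reactants: 1 phloroglucinol; 2 ethyl 3-oxooctanoate
Product: 3 5,7-dihydroxy-4-pentylcoumarin
Conditions: conc. H2SO4, 90 °C, 2 h; ice water, filter
Reagents that add atoms: none
Why: Pechmann condensation (acid-promoted transesterification, ring alkylation by the ketone, dehydration) gives the coumarin; the threefold symmetry of 1 allows only one regioisomer and no stereocentre is formed.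

Step 2
Reactants: 3 5,7-dihydroxy-4-pentylcoumarin; 4 tigloyl chloride
Product: 5 5,7-dihydroxy-8-[(E)-2-methylbut-2-enoyl]-4-pentylcoumarin
Conditions: AlCl3 (4 equiv), ClCH2CH2Cl/PhNO2, 70 °C, 3 h; ice/dilute aq HCl
Reagents that add atoms: none
Why: Friedel–Crafts acylation of 4-alkyl-5,7-dihydroxycoumarins goes to C8 (C6 is buttressed by the 5-OH/4-alkyl peri pair), which places the enone between the lactone oxygen and one free OH, and the aluminium chelate of the o-hydroxyaryl ketone keeps the enone open until the cold acidic quench.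

Step 3
Reactants: 5 5,7-dihydroxy-8-[(E)-2-methylbut-2-enoyl]-4-pentylcoumarin
Product: 7 (8R,9R)-5-hydroxy-8,9-dimethyl-4-pentyl-8,9-dihydro-2H,10H-pyrano[2,3-f]chromene-2,10-dione, via cis-chromanone 6 (not isolated)
Conditions: (−)-quinine (20 mol %), PhCl, 15 °C, 48 h; then MgI2 (1 equiv), 40 °C, 6 h
Reagents that add atoms: none
Why: Key step, a cinchona-alkaloid-catalysed intramolecular oxa-Michael addition: the quinuclidine nitrogen deprotonates the only OH ortho to the enone while the alkaloid OH binds the carbonyl, so the phenolate oxygen adds to one face of the β-carbon and forms O1–C2 with R configuration (the sense established for 7-hydroxy-8-tigloylcoumarins), kinetic protonation gives the cis isomer, and soft enolisation by MgI2 plus the alkaloid base epimerises the α-carbon to the more stable diequatorial trans (R,R) arrangement.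

Step 4
Reactants: 7 (8R,9R)-5-hydroxy-8,9-dimethyl-4-pentyl-8,9-dihydro-2H,10H-pyrano[2,3-f]chromene-2,10-dione
Product: 9 (4S,8R,9R)-5-hydroxy-8,9-dimethyl-4-pentyl-3,4,8,9-tetrahydro-2H,10H-pyrano[2,3-f]chromene-2,10-dione, via boron enolate 8 (not isolated)
Conditions: CuCl (5 mol %), NaOtBu (5 mol %), (R)-DTBM-SEGPHOS (5.5 mol %), HBpin (2.3 equiv), toluene, 0 °C to rt; aq NH4Cl
Reagents that add atoms: none
Why: Copper hydride-catalysed asymmetric conjugate reduction (1,4-hydroboration) of a 4-substituted coumarin: the first equivalent of HBpin masks the phenol, the ligand-bound copper hydride delivers hydride to one face of coumarin C4 to set the S centre, the boron enolate resists over-reduction until work-up, and the chromanone carbonyl should be spared because it is an α-branched, peri-flanked vinylogous carbonate.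

Step 5
Reactants: 10 (1S,5S)-(−)-verbenone
Product: 11 (1S,3R)-3-acetyl-2,2-dimethylcyclobutane-1-carboxylic acid ((−)-cis-pinononic acid)
Conditions: RuCl3 hydrate (2 mol %), NaIO4 (4.2 equiv), EtOAc/MeCN/H2O, rt
Reagents that add atoms: sodium periodate, [Na+].[O-]I(=O)(=O)=O
Why: RuO4-catalysed oxidative cleavage of the enone C=C gives the methyl ketone and an α-keto acid that loses CO2 oxidatively, and the two bridgehead carbons of 10 become the cis-1,3 stereocentres of the cyclobutane untouched.

Step 6
Reactants: 11 (1S,3R)-3-acetyl-2,2-dimethylcyclobutane-1-carboxylic acid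
Product: 12 (1S,3S)-2,2-dimethyl-3-(prop-1-en-2-yl)cyclobutane-1-carboxylic acid
Conditions: Ph3PCH3Br (2.5 equiv), KOtBu (3.4 equiv), THF, 0 °C to rt; dilute aq HCl
Reagents that add atoms: methyltriphenylphosphonium bromide, C[P+](c1ccccc1)(c1ccccc1)c1ccccc1.[Br-]
Why: Wittig methylenation of the methyl ketone on the potassium carboxylate, run cold with preformed ylide so that olefination outruns enolisation and the cis relationship is kept.

Step 7
Reactants: 12 (1S,3S)-2,2-dimethyl-3-(prop-1-en-2-yl)cyclobutane-1-carboxylic acid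
Product: 14 (1S,3S)-2,2-dimethyl-3-(prop-1-en-2-yl)cyclobutane-1-carbaldehyde, via acyl imidazole 13 (not isolated)
Conditions: 1,1'-carbonyldiimidazole (1.1 equiv), CH2Cl2, 0 °C to rt; DIBAL-H (2.2 equiv), −78 °C; aq Rochelle salt
Reagents that add atoms: none
Why: One-pot activation as the acyl imidazole and partial reduction with DIBAL-H at −78 °C stops at the aldehyde through a stable tetrahedral aluminium adduct and touches neither the alkene nor the α-stereocentre.

Step 8
Reactants: 9 (4S,8R,9R)-5-hydroxy-8,9-dimethyl-4-pentyl-3,4,8,9-tetrahydro-2H,10H-pyrano[2,3-f]chromene-2,10-dione; 14 (1S,3S)-2,2-dimethyl-3-(prop-1-en-2-yl)cyclobutane-1-carbaldehyde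
Product: 16 (4S,8R,9R)-6-{[(1R,3S)-2,2-dimethyl-3-(prop-1-en-2-yl)cyclobutyl]methyl}-5-hydroxy-8,9-dimethyl-4-pentyl-3,4,8,9-tetrahydro-2H,10H-pyrano[2,3-f]chromene-2,10-dione, via o-quinone methide 15 (not isolated)
Conditions: (S)-proline (20 mol %), Hantzsch ester (1.3 equiv), 14 (1.3 equiv), CH2Cl2, 35 °C, 36 h
Reagents that add atoms: none
Why: Organocatalytic three-component reductive alkylation (Knoevenagel-type condensation, then Hantzsch ester transfer hydrogenation): the only free ring CH, ortho to the acidic OH, adds to the proline iminium ion of 14, loss of proline gives the o-quinone methide, and fast hydride transfer rearomatises it before the cyclobutane α-carbon can epimerise, so no stereocentre is made or lost.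

Step 9
Reactants: 16 (4S,8R,9R)-6-{[(1R,3S)-2,2-dimethyl-3-(prop-1-en-2-yl)cyclobutyl]methyl}-5-hydroxy-8,9-dimethyl-4-pentyl-3,4,8,9-tetrahydro-2H,10H-pyrano[2,3-f]chromene-2,10-dione; 17 prenyl acetate (3-methylbut-2-en-1-yl acetate)
Product: 19 (3S)-3-[(2R,3R,8R)-8-{[(1R,3S)-2,2-dimethyl-3-(prop-1-en-2-yl)cyclobutyl]methyl}-5-hydroxy-2,3-dimethyl-8-(3-methylbut-2-en-1-yl)-4,7-dioxo-3,4,7,8-tetrahydro-2H-chromen-6-yl]octanoic acid, via ring-opened dipotassium salt 18 (not isolated)
Conditions: KOSiMe3 (2.05 equiv), THF, 0 °C, 20 min; then Pd2(dba)3·CHCl3 (2.5 mol %), (R,R)-DACH-phenyl Trost ligand (7.5 mol %), 17 (1.2 equiv), 0 °C to rt; dilute aq HCl to pH 3, 0 °C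
Reagents that add atoms: potassium trimethylsilanolate, C[Si](C)(C)[O-].[K+]
Why: Proposed new method: catalyst-controlled dearomative linear prenylation of a C-alkylated acylphloroglucinol-type phenolate; KOSiMe3 opens the aryl lactone without water to the carboxylate/7-phenolate dipotassium salt (the chelated 5-OH stays protonated), zerovalent palladium ionises prenyl acetate to a 1,1-dimethylallyl palladium cation held in the chiral pocket, O-prenylation of phenolate or carboxylate is reversible under these conditions, outer-sphere attack of the soft ring carbon C8 (it carries a primary alkyl group and is less shielded than C6 with its branched chain) on the unsubstituted allyl terminus is made irreversible by tautomerisation to the acidic enol, and the ligand walls select the face of the flat nucleophile so that C8 forms with R configuration whatever the remote stereocentres; the closest known reaction types are the palladium-catalysed asymmetric allylic dearomatisation of 1-substituted 2-naphthols, the asymmetric linear prenylation of oxindoles, and the non-stereoselective base- or palladium-mediated dearomative allylation of acylphloroglucinols.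

## Compound list
1 | phloroglucinol (benzene-1,3,5-triol) | Oc1cc(O)cc(O)c1 | starting material
2 | ethyl 3-oxooctanoate | CCCCCC(=O)CC(=O)OCC | starting material
3 | 5,7-dihydroxy-4-pentylcoumarin | CCCCCC1=CC(=O)Oc2cc(O)cc(O)c21 | intermediate
4 | tigloyl chloride ((E)-2-methylbut-2-enoyl chloride) | C/C=C(\C)C(=O)Cl | starting material
5 | 5,7-dihydroxy-8-[(E)-2-methylbut-2-enoyl]-4-pentylcoumarin | CCCCCC1=CC(=O)Oc2c(C(=O)/C(C)=C/C)c(O)cc(O)c21 | intermediate
6 | (8R,9S)-5-hydroxy-8,9-dimethyl-4-pentyl-8,9-dihydro-2H,10H-pyrano[2,3-f]chromene-2,10-dione (cis-chromanone) | CCCCCC1=CC(=O)Oc2c1c(O)cc3c2C(=O)[C@@H](C)[C@@H](C)O3 | intermediate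
7 | (8R,9R)-5-hydroxy-8,9-dimethyl-4-pentyl-8,9-dihydro-2H,10H-pyrano[2,3-f]chromene-2,10-dione (trans-chromanone) | CCCCCC1=CC(=O)Oc2c1c(O)cc3c2C(=O)[C@H](C)[C@@H](C)O3 | intermediate
8 | boron enolate of 9: 2-(pinacolboryloxy)-4H-chromene ketene acetal with the phenol as its O-Bpin ether | CCCCC[C@H]1C=C(OB4OC(C)(C)C(C)(C)O4)Oc2c1c(OB5OC(C)(C)C(C)(C)O5)cc3c2C(=O)[C@H](C)[C@@H](C)O3 | intermediate
9 | (4S,8R,9R)-5-hydroxy-8,9-dimethyl-4-pentyl-3,4,8,9-tetrahydro-2H,10H-pyrano[2,3-f]chromene-2,10-dione | CCCCC[C@H]1CC(=O)Oc2c1c(O)cc3c2C(=O)[C@H](C)[C@@H](C)O3 | intermediate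
10 | (1S,5S)-(−)-verbenone | CC1=CC(=O)[C@H]2C[C@@H]1C2(C)C | starting material
11 | (1S,3R)-3-acetyl-2,2-dimethylcyclobutane-1-carboxylic acid | OC(=O)[C@H]1C[C@@H](C(C)=O)C1(C)C | intermediate
12 | (1S,3S)-2,2-dimethyl-3-(prop-1-en-2-yl)cyclobutane-1-carboxylic acid | OC(=O)[C@H]1C[C@@H](C(C)=C)C1(C)C | intermediate
13 | [(1S,3S)-2,2-dimethyl-3-(prop-1-en-2-yl)cyclobutyl](imidazol-1-yl)methanone | O=C(n1ccnc1)[C@H]1C[C@@H](C(C)=C)C1(C)C | intermediate
14 | (1S,3S)-2,2-dimethyl-3-(prop-1-en-2-yl)cyclobutane-1-carbaldehyde | O=C[C@H]1C[C@@H](C(C)=C)C1(C)C | intermediate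
15 | o-quinone methide from 9 and 14 (exocyclic C=CH-cyclobutyl at ring position 6, C5 carbonyl) | CCCCC[C@H]1CC(=O)OC2=C1C(=O)C(=C[C@H]4C[C@@H](C(C)=C)C4(C)C)C3=C2C(=O)[C@H](C)[C@@H](C)O3 | intermediate
16 | (4S,8R,9R)-6-{[(1R,3S)-2,2-dimethyl-3-(prop-1-en-2-yl)cyclobutyl]methyl}-5-hydroxy-8,9-dimethyl-4-pentyl-3,4,8,9-tetrahydro-2H,10H-pyrano[2,3-f]chromene-2,10-dione | CCCCC[C@H]1CC(=O)Oc2c1c(O)c(C[C@H]4C[C@@H](C(C)=C)C4(C)C)c3c2C(=O)[C@H](C)[C@@H](C)O3 | intermediate
17 | prenyl acetate (3-methylbut-2-en-1-yl acetate) | CC(=O)OCC=C(C)C | starting material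
18 | dipotassium salt (carboxylate and 7-phenolate) of (3S)-3-[(2R,3R)-8-{[(1R,3S)-2,2-dimethyl-3-(prop-1-en-2-yl)cyclobutyl]methyl}-5,7-dihydroxy-2,3-dimethyl-4-oxochroman-6-yl]octanoic acid | [K+].[K+].CCCCC[C@@H](CC(=O)[O-])c1c([O-])c(C[C@H]4C[C@@H](C(C)=C)C4(C)C)c2O[C@H](C)[C@@H](C)C(=O)c2c1O | intermediate
19 | (3S)-3-[(2R,3R,8R)-8-{[(1R,3S)-2,2-dimethyl-3-(prop-1-en-2-yl)cyclobutyl]methyl}-5-hydroxy-2,3-dimethyl-8-(3-methylbut-2-en-1-yl)-4,7-dioxo-3,4,7,8-tetrahydro-2H-chromen-6-yl]octanoic acid (CNP0208815.1) | C=C(C)[C@@H]1C[C@H](C[C@@]2(CC=C(C)C)C(=O)C([C@@H](CCCCC)CC(=O)O)=C(O)C3=C2O[C@H](C)[C@@H](C)C3=O)C1(C)C | target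

## Count and risks
Total step count: 9.
Longest linear sequence: 6 steps (1, 2, 3, 4, 8, 9). The cyclobutane branch (5, 6, 7) joins at step 8.

**Risk 1, step 9 (the proposed new step).**
- The neopentyl-like group on C8 may slow C-attack inside the ligand pocket.
- C6 or oxygen may compete with C8.
- The facial selectivity is untested.

Fallback with known chemistry: setting out from 16, the lactone is opened with aqueous KOH to the salt 18. The phenolate is alkylated with prenyl bromide at 0 °C, the classical base-mediated alkylative dearomatisation used for hop β-acids. Without a catalyst both faces react, so 19 forms together with the C8 epimer of the target F1. The two diastereomers are separated by reversed-phase chromatography or through their (R)-1-phenylethylammonium salts. The fallback comes back to the route at 19.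

**Risk 2, step 8.**
- Phenol 9 is a weaker carbon nucleophile than a true 1,3-dione.
- Proline may slowly open the aryl lactone.
- The o-quinone methide can tautomerise to an alkenylphenol, which would erase the cyclobutane α-centre.

Fallback, setting out from 9 and 14:
- 9 is iodinated at its only free ring position (N-iodosuccinimide, MeCN) to the 6-iodo lactone F2.
- 14 is reduced with NaBH4 to the cyclobutylmethanol F3 and converted (I2, PPh3, imidazole) into the cyclobutylmethyl iodide F4.
- Iodine–lithium exchange (t-BuLi, Et2O, −78 °C) and capture with B-methoxy-9-BBN give the lithium alkyl(methoxy)borate F5.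
- F5 is joined to F2 in a B-alkyl Suzuki–Miyaura coupling (Pd(dppf)Cl2, aq K3PO4, DMF, 50 °C).

The aqueous base opens the lactone, so the coupling product is the salt 18. There the fallback comes back to the route (dried, then the palladium stage of step 9).

**Risk 3, step 4.**
- The electron-rich coumarin may react slowly.
- The copper hydride may reduce the chromanone carbonyl instead.

Fallback: setting out from 7, plain hydrogenation (H2, palladium on carbon, EtOAc) saturates only the coumarin C3–C4 bond. It gives 9 and the 4R epimer of the lactone F6 in about equal amounts. They are diastereomers because C8 and C9 are already fixed, so they are separated by chromatography or crystallisation. The fallback comes back to the route at 9.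

## Further compounds
F1 | step 9 | C8 epimer of the target ((8S) configuration, all other centres as in 19) | C=C(C)[C@@H]1C[C@H](C[C@]2(CC=C(C)C)C(=O)C([C@@H](CCCCC)CC(=O)O)=C(O)C3=C2O[C@H](C)[C@@H](C)C3=O)C1(C)C
F2 | step 8 | 6-iodo lactone ((4S,8R,9R)-5-hydroxy-6-iodo-8,9-dimethyl-4-pentyl-3,4,8,9-tetrahydro-2H,10H-pyrano[2,3-f]chromene-2,10-dione) | CCCCC[C@H]1CC(=O)Oc2c1c(O)c(I)c3c2C(=O)[C@H](C)[C@@H](C)O3
F3 | step 8 | cyclobutylmethanol ([(1S,3S)-2,2-dimethyl-3-(prop-1-en-2-yl)cyclobutyl]methanol) | OC[C@H]1C[C@@H](C(C)=C)C1(C)C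
F4 | step 8 | cyclobutylmethyl iodide ((1S,3S)-1-(iodomethyl)-2,2-dimethyl-3-(prop-1-en-2-yl)cyclobutane) | IC[C@H]1C[C@@H](C(C)=C)C1(C)C
F5 | step 8 | lithium alkyl(methoxy)borate (B-methoxy-9-BBN ate complex of the cyclobutylmethyl group) | [Li+].CO[B-]1(C[C@H]2C[C@@H](C(C)=C)C2(C)C)C2CCCC1CCC2
F6 | step 4 | 4R epimer of the lactone ((4R,8R,9R)-5-hydroxy-8,9-dimethyl-4-pentyl-3,4,8,9-tetrahydro-2H,10H-pyrano[2,3-f]chromene-2,10-dione) | CCCCC[C@@H]1CC(=O)Oc2c1c(O)cc3c2C(=O)[C@H](C)[C@@H](C)O3
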